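Late in the earlier runs, at 25 h, the idle adduct reads 6.2 % in beta, 10.0 % in alpha and 8.2 % in delta.

| setting | beta | alpha | delta | flask |
|---|---|---|---|---|
| substrate | 0.067 M (in portions, 4) | 0.15 M (in portions, 4) | 0.10 M (in portions, 4) | 0.10 M (in portions, 4) |
| enzyme | 1.8 µM | 1.8 µM | 3.6 µM | 1.8 µM |
| remark | run made earlier; portions every 3.0 h | run made earlier; portions every 3.0 h | run made earlier; portions every 3.0 h | the portions of substrate follow each other after 3.0 h, the first at the start |
| time |  |  |  | 25 h |

- beta (time / h: idle adduct / %, product / %, substrate / %): 2.00: 0.3, 0.1, 23.2; 3.00: 0, 3.8, 24.7; 6.00: 0, 3.8, 46.9; 10.0: 2.7, 7.2, 90.4; 15.0: 4.1, 13.3, 83.5; 25.0: 6.2, 27.2, 70.2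
- alpha (time / h: idle adduct / %, product / %, substrate / %): 4.00: 0, 2.6, 48.1; 8.00: 1.1, 6.2, 69.2; 12.0: 3.0, 11.6, 90.4; 15.0: 4.4, 10.7, 84.7; 20.0: 6.2, 17.5, 78.4; 25.0: 10.0, 23.0, 73.2
- delta (time / h: idle adduct / %, product / %, substrate / %): 5.00: 0.6, 6.0, 44.4; 10.0: 4.3, 16.0, 82.9; 15.0: 8.6, 25.6, 70.6; 20.0: 8.1, 35.3, 62.4; 25.0: 8.2, 43.1, 51.7

(standard deviation of a reading: 1 percentage point)

- a species is counted by the substrate in it: one idle adduct counts as two
- amounts and yields of product count idle adduct too
- what was read earlier has a scatter of 1 percentage point, one standard deviation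
- in an amount of product, one idle adduct counts as one product

- amount of idle adduct in percent of the substrate charged, at 2.5 h, 8.0 h and 25 h

1. Compare two amounts: [A], the idle adduct, and [S][P], free substrate times free product. Let y, s and p be the adduct, substrate and product readings as fractions of the charge c. One adduct counts double in y and once in p, so [A] = yc/2 and [P] = (p − y/2)c.

2. The ratio [A]/([S][P]) at 25.0 h reads 2.73 /M in beta, 2.53 /M in alpha and 2.03 /M in delta. Their mean is 2.43 /M: K, the association constant of substrate and product.

3. Delta at 15.0 h already reads 2.86 /M, more than its 2.03 /M at 25.0 h. So my own reckoning lets the adduct follow K at each moment, with no lag.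

4. Substituting gives y = 2Kcsp/(1 + Kcs). Beta and alpha have the flask's enzyme, and their late product gain per mean substrate gives a pseudo-first-order constant k = 0.0168 /h.

5. For the flask, p is k times the time sum of s. At 2.5 h, p = 1.05 % and s = 23.9 %, so y = 0.116 %. At 8.0 h, p = 6.31 % and s = 68.7 %, so y = 1.81 %. At 25 h, the means of beta and alpha give s = 71.7 % and p = 25.1 %, so y = 7.46 %.

6. The forecast gives 0.03 %, 0.6 % and 7.5 %, and its grounds include this: “which suggests equilibrium with a relaxation time of several hours”. Its first two values are lower than mine.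

The flask gives 0.109 %, 1.50 % and 7.00 %.

    substrate + enzyme ⇌ complex (K = 4.40 /M, k = 4.20 × 10⁶ /M/h)
    enzyme → spent catalyst (k = 3.70 × 10⁻⁵ /h)
    substrate + product ⇌ idle adduct, settled at all times (K = 2.30 /M)
    complex → enzyme + product (k = 2400 /h)

At 25.0 h the flask holds substrate 71.8 % and product 24.7 %, and K turns these into 7.35 % of idle adduct. At 250 h the flask holds substrate 2.17 % and product 97.3 %, and K turns these into 1.02 %, against 0.967 % of idle adduct in the flask.

The runs are calculated from invented constants; the scatter is artificial.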